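Ring A is disconnected, after removal of the allyl ester and the silyl ether, at C3–C4 and C1–C6 into a 1,3-bis(silyloxy)diene carried by a ring B aryl 3-oxopentanoate and 4,4-dimethoxybut-3-en-2-one.
Enabling feature: ring A is an orsellinate (C1 bears the ester carbonyl C7, C2 OH, C3 CH2OH, C4 OMe, C5 H, C6 CH3), so its alternating oxygens divide it into a nucleophilic β-ketoester unit C1–C3 and an electrophilic unit C4–C6 (acetal carbon C4, ketone carbon C6).
The depside C–O bond is cut next (acylketene plus the 4-hydroxyl of ring B), then the ketoester C2–C3 bond (Meldrum's acid plus 3-silyloxypropanoic acid).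
Forward: ring B is bought intact as atraric acid and re-esterified as its allyl ester, the five-carbon chain is hung on its 4-oxygen, ring A is closed last on that ester, and two deprotections finish.
Stereochemistry: the target has no stereocentre and no stereogenic double bond; all geometry in the diene is erased on aromatisation.

Key step: step 9

Assumption: the double-bond geometry of the silylated diene (drawn 1E,3Z) and of the open-chain adduct is of no consequence because both are lost when ring A aromatises; mixtures of geometric isomers would serve equally, and the adduct is racemic at its one sp3 centre.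

Step 1
Reactants: 1 methyl 2,4-dihydroxy-3,6-dimethylbenzoate (atraric acid)
Product: 2 2,4-dihydroxy-3,6-dimethylbenzoic acid
Conditions: conc. H2SO4, 0 °C → rt; then poured onto ice
Reagents that add atoms: water, O
Why: Acid-catalysed ester hydrolysis by the unimolecular acylium pathway (A_AC1): the di-ortho-substituted, electron-rich benzoate ionises in cold sulfuric acid to an acylium ion that water captures on quenching, the classical way to open hindered benzoates that resist saponification, and the cold protonated medium suppresses decarboxylation.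

Step 2
Reactants: 2 2,4-dihydroxy-3,6-dimethylbenzoic acid
Product: 3 allyl 2,4-dihydroxy-3,6-dimethylbenzoate
Conditions: allyl bromide (1.1 equiv), KHCO3 (1.2 equiv), DMF, rt
Reagents that add atoms: allyl bromide, C=CCBr
Why: Carboxylate O-alkylation (SN2): bicarbonate deprotonates only the carboxylic acid, so allyl bromide esterifies it and both phenols stay free.

Step 3
Reactants: 4 methyl 3-hydroxypropanoate
Product: 5 methyl 3-(triisopropylsilyloxy)propanoate
Conditions: TIPSCl, imidazole, DMF, 0 °C → rt
Reagents that add atoms: chlorotriisopropylsilane, CC(C)[Si](Cl)(C(C)C)C(C)C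
Why: Imidazole-promoted O-silylation of a primary alcohol; the bulky silyl ether is chosen because it must later survive TiCl4.

Step 4
Reactants: 5 methyl 3-(triisopropylsilyloxy)propanoate
Product: 6 3-(triisopropylsilyloxy)propanoic acid
Conditions: LiOH·H2O, THF/H2O, 0 °C → rt; then 1 M HCl to pH 3 at 0 °C
Reagents that add atoms: lithium hydroxide, [Li+].[OH-]
Why: Saponification of an unhindered methyl ester (B_AC2); cold aqueous LiOH and brief acidification to pH 3 leave the primary triisopropylsilyl ether intact.

Step 5
Reactants: 6 3-(triisopropylsilyloxy)propanoic acid; 7 Meldrum's acid (2,2-dimethyl-1,3-dioxane-4,6-dione)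
Product: 8 5-[1-hydroxy-3-(triisopropylsilyloxy)propylidene]-2,2-dimethyl-1,3-dioxane-4,6-dione
Conditions: DCC, DMAP, CH2Cl2, 0 °C → rt; filtration, cold aqueous KHSO4 wash
Reagents that add atoms: none
Why: Carbodiimide/DMAP C-acylation of Meldrum's acid: the activated acid is passed by DMAP to the highly acidic methylene carbon and the product is held as its hydrogen-bonded enol.

Step 6
Reactants: 8 5-[1-hydroxy-3-(triisopropylsilyloxy)propylidene]-2,2-dimethyl-1,3-dioxane-4,6-dione; 3 allyl 2,4-dihydroxy-3,6-dimethylbenzoate
Product: 10 allyl 2-hydroxy-3,6-dimethyl-4-{[3-oxo-5-(triisopropylsilyloxy)pentanoyl]oxy}benzoate, via acylketene 9 (not isolated)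
Conditions: toluene, 90–110 °C (8 in slight excess)
Reagents that add atoms: none
Why: Acylketene trapping: thermal cycloreversion of the acyl Meldrum's acid expels acetone and CO2 to give acylketene 9, whose sp carbon is captured under neutral conditions by the free 4-hydroxyl of 3, while the 2-hydroxyl stays locked in its hydrogen bond to the ester and is flanked on both sides.

Step 7
Reactants: 10 allyl 2-hydroxy-3,6-dimethyl-4-{[3-oxo-5-(triisopropylsilyloxy)pentanoyl]oxy}benzoate
Product: 11 allyl 4-{[(1E,3Z)-1,3-bis(trimethylsilyloxy)-5-(triisopropylsilyloxy)penta-1,3-dien-1-yl]oxy}-3,6-dimethyl-2-(trimethylsilyloxy)benzoate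
Conditions: TMSOTf (3.3 equiv), Et3N (4 equiv), Et2O, 0 °C → rt; ammonium triflate layer removed under argon, used crude at once
Reagents that add atoms: trimethylsilyl trifluoromethanesulfonate, C[Si](C)(C)OS(=O)(=O)C(F)(F)F
Why: Soft enolisation with a silyl triflate and a tertiary amine: the phenol and the keto-enol are O-silylated, then silylation of the ester carbonyl acidifies the γ-hydrogens so that Et3N completes the 1,3-bis(silyloxy)diene without a strong base that could attack the aryl ester or the ring methyl groups.

Step 8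
Reactants: 12 1,1-dimethoxyethene
Product: 13 4,4-dimethoxybut-3-en-2-one
Conditions: acetyl chloride, Et3N, Et2O, 0 °C → rt; distillation
Reagents that add atoms: acetyl chloride, CC(=O)Cl
Why: C-acylation of an electron-rich ketene acetal: its β-carbon adds to the acid chloride and the amine removes HCl, giving the push-pull enone.

Step 9
Reactants: 11 allyl 4-{[(1E,3Z)-1,3-bis(trimethylsilyloxy)-5-(triisopropylsilyloxy)penta-1,3-dien-1-yl]oxy}-3,6-dimethyl-2-(trimethylsilyloxy)benzoate; 13 4,4-dimethoxybut-3-en-2-one
Product: 15 allyl 2-hydroxy-4-({2-hydroxy-4-methoxy-6-methyl-3-[(triisopropylsilyloxy)methyl]benzoyl}oxy)-3,6-dimethylbenzoate, via open-chain adduct 14 (not isolated)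
Conditions: 13 (1.3 equiv), TiCl4 (1.5 equiv), CH2Cl2, −78 → 0 °C; then cold 0.5 M HCl
Reagents that add atoms: none
Why: TiCl4 binds the carbonyl oxygen of 13 and makes its ketene-acetal carbon (future C4) the most electrophilic site; the terminal carbon of diene 11 (future C3) adds there and methoxide leaves, giving open-chain adduct 14 (drawn as its silyl ketene acetal, possibly titanium-bound in the flask), whose ketene acetal carbon (future C1) then attacks the activated methyl ketone (future C6) in an intramolecular Mukaiyama aldol addition, and loss of water with enolisation of the C2 carbonyl gives the arene. The closest known reaction type is the TiCl4-mediated formal [3+3] cyclocondensation of 1,3-bis(silyloxy)buta-1,3-dienes with 3-alkoxy-enones and 3-oxo ketene acetals, which delivers 4-alkoxysalicylates; new here are only the aryl ester on the diene and the silyloxymethyl group at its terminus. Ring A closes in a 6-(enolexo)-exo-trig aldol mode (C1 onto the C6 carbonyl), which needs the C4=C5 enol ether of 14 to hold C3 and the acetyl group cis, a geometry reachable under the Lewis acid, and the closure is made irreversible by dehydrative aromatisation. No stereocentre is formed: the single sp3 centre of 14 and all double-bond geometry are erased in the arene. The selectivity needed is regiochemical (diene terminus to the acetal carbon, central carbon to the ketone) and chemoselective (no ionisation of the C–O bond at the silyloxymethyl carbon); the first follows from the terminus being the most nucleophilic carbon of the diene and the doubly oxygenated carbon of the activated enone its most cation-stabilised electrophilic site, the second from the low temperature and the weakly Lewis-basic, bulky triisopropylsilyl ether. Aqueous acid in the work-up removes the aryl trimethylsilyl ether of ring B, so that 15 should be isolated with both phenols free and the methoxy group already in place at C4.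

Step 10
Reactants: 15 allyl 2-hydroxy-4-({2-hydroxy-4-methoxy-6-methyl-3-[(triisopropylsilyloxy)methyl]benzoyl}oxy)-3,6-dimethylbenzoate
Product: 16 allyl 2-hydroxy-4-{[2-hydroxy-3-(hydroxymethyl)-4-methoxy-6-methylbenzoyl]oxy}-3,6-dimethylbenzoate
Conditions: Bu4NF (1.5 equiv), AcOH (1.5 equiv), THF, 0 °C → rt
Reagents that add atoms: none
Why: Fluoride-induced cleavage of the silicon–oxygen bond, driven by the strong Si–F bond; the acetic acid buffer keeps the medium from turning basic so that the depside ester is not cleaved and the salicyl alcohol does not eliminate.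

Step 11
Reactants: 16 allyl 2-hydroxy-4-{[2-hydroxy-3-(hydroxymethyl)-4-methoxy-6-methylbenzoyl]oxy}-3,6-dimethylbenzoate
Product: 17 3-alpha-hydroxybarbatic acid (2-hydroxy-4-{[2-hydroxy-3-(hydroxymethyl)-4-methoxy-6-methylbenzoyl]oxy}-3,6-dimethylbenzoic acid)
Conditions: Pd(PPh3)4 (5 mol %), morpholine (3 equiv), THF, rt; then cold dilute HCl wash
Reagents that add atoms: none
Why: Tsuji–Trost deallylation: zerovalent palladium ionises the allyl ester to a π-allyl complex and the carboxylate, and morpholine captures the allyl unit irreversibly at room temperature, conditions that touch neither the hindered depside ester nor the benzylic alcohol.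

Compound list
1 | methyl 2,4-dihydroxy-3,6-dimethylbenzoate (atraric acid) | COC(=O)c1c(C)cc(O)c(C)c1O | starting material
2 | 2,4-dihydroxy-3,6-dimethylbenzoic acid | OC(=O)c1c(C)cc(O)c(C)c1O | intermediate
3 | allyl 2,4-dihydroxy-3,6-dimethylbenzoate | C=CCOC(=O)c1c(C)cc(O)c(C)c1O | intermediate
4 | methyl 3-hydroxypropanoate | COC(=O)CCO | starting material
5 | methyl 3-(triisopropylsilyloxy)propanoate | COC(=O)CCO[Si](C(C)C)(C(C)C)C(C)C | intermediate
6 | 3-(triisopropylsilyloxy)propanoic acid | OC(=O)CCO[Si](C(C)C)(C(C)C)C(C)C | intermediate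
7 | Meldrum's acid (2,2-dimethyl-1,3-dioxane-4,6-dione) | CC1(C)OC(=O)CC(=O)O1 | starting material
8 | 5-[1-hydroxy-3-(triisopropylsilyloxy)propylidene]-2,2-dimethyl-1,3-dioxane-4,6-dione | CC(C)[Si](C(C)C)(C(C)C)OCCC(O)=C1C(=O)OC(C)(C)OC1=O | intermediate
9 | acylketene, 5-(triisopropylsilyloxy)pent-1-ene-1,3-dione | CC(C)[Si](C(C)C)(C(C)C)OCCC(=O)C=C=O | intermediate (not isolated)
10 | allyl 2-hydroxy-3,6-dimethyl-4-{[3-oxo-5-(triisopropylsilyloxy)pentanoyl]oxy}benzoate | CC(C)[Si](C(C)C)(C(C)C)OCCC(=O)CC(=O)Oc1cc(C)c(C(=O)OCC=C)c(O)c1C | intermediate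
11 | allyl 4-{[(1E,3Z)-1,3-bis(trimethylsilyloxy)-5-(triisopropylsilyloxy)penta-1,3-dien-1-yl]oxy}-3,6-dimethyl-2-(trimethylsilyloxy)benzoate | CC(C)[Si](C(C)C)(C(C)C)OC/C=C(O[Si](C)(C)C)/C=C(/O[Si](C)(C)C)Oc1cc(C)c(C(=O)OCC=C)c(O[Si](C)(C)C)c1C | intermediate
12 | 1,1-dimethoxyethene | C=C(OC)OC | starting material
13 | 4,4-dimethoxybut-3-en-2-one | CC(=O)C=C(OC)OC | intermediate
14 | open-chain adduct, allyl 4-{[(1E,5E)-5-methoxy-3,7-dioxo-4-[(triisopropylsilyloxy)methyl]-1-(trimethylsilyloxy)octa-1,5-dien-1-yl]oxy}-3,6-dimethyl-2-(trimethylsilyloxy)benzoate (racemic) | CC(=O)/C=C(OC)\C(CO[Si](C(C)C)(C(C)C)C(C)C)C(=O)/C=C(/O[Si](C)(C)C)Oc1cc(C)c(C(=O)OCC=C)c(O[Si](C)(C)C)c1C | intermediate (not isolated)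
15 | allyl 2-hydroxy-4-({2-hydroxy-4-methoxy-6-methyl-3-[(triisopropylsilyloxy)methyl]benzoyl}oxy)-3,6-dimethylbenzoate | COc1cc(C)c(C(=O)Oc2cc(C)c(C(=O)OCC=C)c(O)c2C)c(O)c1CO[Si](C(C)C)(C(C)C)C(C)C | intermediate
16 | allyl 2-hydroxy-4-{[2-hydroxy-3-(hydroxymethyl)-4-methoxy-6-methylbenzoyl]oxy}-3,6-dimethylbenzoate | COc1cc(C)c(C(=O)Oc2cc(C)c(C(=O)OCC=C)c(O)c2C)c(O)c1CO | intermediate
17 | 3-alpha-hydroxybarbatic acid | COc1cc(C)c(C(=O)Oc2cc(C)c(C(=O)O)c(O)c2C)c(O)c1CO | target

Total steps: 11. Longest linear sequence: 8 steps (4 → 5 → 6 → 8 → 10 → 11 → 15 → 16 → 17, that is steps 3, 4, 5, 6, 7, 9, 10 and 11).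

Steps most likely to fail

Step 9. The oxygen on the future C3 carbon may be lost before or after the carbon–carbon bond formation. At the diene terminus the silyloxy group is allylic and can be ionised or eliminated by TiCl4 (vinyl ketone formation). In the product the same carbon is an ortho-hydroxybenzylic ether that a titanium phenoxide can expel. Fallback: ring A is closed by the same cyclocondensation without the C3 carbon, which is introduced afterwards. Setting out from 3, acetylketene generated from 2,2,6-trimethyl-4H-1,3-dioxin-4-one (xylene, 135 °C) should give allyl 2-hydroxy-3,6-dimethyl-4-[(3-oxobutanoyl)oxy]benzoate F1. TMSOTf/Et3N should convert it into allyl 4-{[(1E)-1,3-bis(trimethylsilyloxy)buta-1,3-dien-1-yl]oxy}-3,6-dimethyl-2-(trimethylsilyloxy)benzoate F2. Condensation of F2 with 13 under TiCl4 should give allyl 2-hydroxy-4-[(2-hydroxy-4-methoxy-6-methylbenzoyl)oxy]-3,6-dimethylbenzoate F3. Magnesium-directed ortho-formylation (MgCl2, Et3N, paraformaldehyde, MeCN, reflux) can take place only at C3 of ring A, the single free position ortho to a phenol, and should give allyl 4-[(3-formyl-2-hydroxy-4-methoxy-6-methylbenzoyl)oxy]-2-hydroxy-3,6-dimethylbenzoate F4. Reduction of the aldehyde with NaBH4 (THF/EtOH, −20 °C) rejoins the route at 16.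

Step 7. Under the amine base the aryl β-ketoester may expel the ring B phenoxide (acylketene formation). Alternatively, the weakly Lewis-basic aryl ester carbonyl may not be silylated, so that enolisation stops at the mono(silyl enol ether). Fallback: ring A is built on an allyl ester and the depside bond is made afterwards by esterification. Setting out from 8, thermolysis in the presence of allyl alcohol (toluene, 90 °C) should give allyl 3-oxo-5-(triisopropylsilyloxy)pentanoate F5. Bis-silylation (TMSOTf, Et3N, Et2O) should give (1E,3Z)-1-(allyloxy)-1,3-bis(trimethylsilyloxy)-5-(triisopropylsilyloxy)penta-1,3-diene F6. Cyclocondensation of F6 with 13 under TiCl4 should give allyl 2-hydroxy-4-methoxy-6-methyl-3-[(triisopropylsilyloxy)methyl]benzoate F7. Pd(PPh3)4 with morpholine should release 2-hydroxy-4-methoxy-6-methyl-3-[(triisopropylsilyloxy)methyl]benzoic acid F8. Condensation of F8 with phenol 3 by trifluoroacetic anhydride in toluene at rt, in which the mixed anhydride acylates the unchelated 4-hydroxyl, rejoins the route at 15.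

Step 6. At the temperature needed for the cycloreversion the β-silyloxy ketone unit may eliminate triisopropylsilanol, or the acylketene may dimerise faster than the ortho-substituted phenol traps it. Fallback: the order of bond formation is reversed, the aryl ester being made first and the ketone carbon–carbon bond second at room temperature. Setting out from 3 and 7, heating in toluene (90 °C) should open Meldrum's acid at the 4-hydroxyl to give 3-{4-[(allyloxy)carbonyl]-3-hydroxy-2,5-dimethylphenoxy}-3-oxopropanoic acid F9. Acid 6 is converted with 1,1'-carbonyldiimidazole (THF, rt) into 1-[3-(triisopropylsilyloxy)propanoyl]-1H-imidazole F10. Decarboxylative Claisen condensation of the magnesium salt of F9 (MgCl2, Et3N, MeCN/THF, rt) with F10 rejoins the route at 10.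

Further compounds
F1 | step 9 | allyl 2-hydroxy-3,6-dimethyl-4-[(3-oxobutanoyl)oxy]benzoate | CC(=O)CC(=O)Oc1cc(C)c(C(=O)OCC=C)c(O)c1C
F2 | step 9 | allyl 4-{[(1E)-1,3-bis(trimethylsilyloxy)buta-1,3-dien-1-yl]oxy}-3,6-dimethyl-2-(trimethylsilyloxy)benzoate | C=C(O[Si](C)(C)C)/C=C(/O[Si](C)(C)C)Oc1cc(C)c(C(=O)OCC=C)c(O[Si](C)(C)C)c1C
F3 | step 9 | allyl 2-hydroxy-4-[(2-hydroxy-4-methoxy-6-methylbenzoyl)oxy]-3,6-dimethylbenzoate | COc1cc(C)c(C(=O)Oc2cc(C)c(C(=O)OCC=C)c(O)c2C)c(O)c1
F4 | step 9 | allyl 4-[(3-formyl-2-hydroxy-4-methoxy-6-methylbenzoyl)oxy]-2-hydroxy-3,6-dimethylbenzoate | COc1cc(C)c(C(=O)Oc2cc(C)c(C(=O)OCC=C)c(O)c2C)c(O)c1C=O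
F5 | step 7 | allyl 3-oxo-5-(triisopropylsilyloxy)pentanoate | CC(C)[Si](C(C)C)(C(C)C)OCCC(=O)CC(=O)OCC=C
F6 | step 7 | (1E,3Z)-1-(allyloxy)-1,3-bis(trimethylsilyloxy)-5-(triisopropylsilyloxy)penta-1,3-diene | CC(C)[Si](C(C)C)(C(C)C)OC/C=C(O[Si](C)(C)C)/C=C(/O[Si](C)(C)C)OCC=C
F7 | step 7 | allyl 2-hydroxy-4-methoxy-6-methyl-3-[(triisopropylsilyloxy)methyl]benzoate | COc1cc(C)c(C(=O)OCC=C)c(O)c1CO[Si](C(C)C)(C(C)C)C(C)C
F8 | step 7 | 2-hydroxy-4-methoxy-6-methyl-3-[(triisopropylsilyloxy)methyl]benzoic acid | COc1cc(C)c(C(=O)O)c(O)c1CO[Si](C(C)C)(C(C)C)C(C)C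
F9 | step 6 | 3-{4-[(allyloxy)carbonyl]-3-hydroxy-2,5-dimethylphenoxy}-3-oxopropanoic acid | OC(=O)CC(=O)Oc1cc(C)c(C(=O)OCC=C)c(O)c1C
F10 | step 6 | 1-[3-(triisopropylsilyloxy)propanoyl]-1H-imidazole | CC(C)[Si](C(C)C)(C(C)C)OCCC(=O)n1ccnc1
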